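## Retrosynthetic overview

1. Feature used: ring B is a phenol. C4' (OH) sits between two alkylated carbons (C3' prenyl, C5' (S)-4-hydroxy-3-methylbutyl), C2' and C6' are CH, and C1' is bonded to C2 of ring C. C2'–C6' are therefore the five carbons of a 3,5-dialkyl-4H-pyran-4-one, and C1' takes the place of its ring oxygen.
2. Key disconnection: C1'–C2' and C1'–C6' are cut together. C1' becomes the 2-methyl carbon of 3,6-dimethoxy-5,7-bis(MOM-oxy)-2-methylchromone, and the rest of ring B becomes the pyranone.
3. Chromone: ring A comes from the symmetric bis-MOM ether of 2-methoxyresorcinol. C–H borylation/oxidation installs the future O1 as the only free phenol, so no 6-OMe/8-OMe ambiguity can arise. Bromination and Weinreb acylation add C4–C3, and Kostanecki–Robinson acetylation closes ring C.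
4. Pyranone: 6-methylhept-5-en-2-one, as its dimethylhydrazone, is alkylated with the one-carbon-homologated Roche-ester iodide I–CH2CH2–CH(CH3)–CH2OTBS. The C3 iodide itself would leave the side chain one CH2 short. Both α-carbons are then formylated and the product is cyclodehydrated.
5. Order of rings: A (bought), C (step 5), pyranone (step 13), B (step 14). One acid step then removes both MOM groups and the silyl group.

Key step: step 14

Remark on the chemistry: the side-chain centre in the given SMILES is (S). The ester carbon of the Roche ester becomes the chain and its CH2OH stays the CH2OH of the target, so the (R)-ester is the correct enantiomer.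

## Route

Step 1
Reactants: 1 2-methoxybenzene-1,3-diol (2-methoxyresorcinol)
Product: 2 2-methoxy-1,3-bis(methoxymethoxy)benzene
Conditions: MOMCl (2.5 equiv), i-Pr2NEt (3 equiv), CH2Cl2, 0 °C → rt
Reagents that add atoms: chloromethyl methyl ether, COCCl
Why: Williamson-type O-alkylation of both phenols with the reactive chloromethyl ether gives MOM ethers that tolerate the later organometallic, basic and hot-anhydride steps and fall only in the final acid step.

Step 2
Reactants: 2 2-methoxy-1,3-bis(methoxymethoxy)benzene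
Product: 4 4-methoxy-3,5-bis(methoxymethoxy)phenol, via aryl pinacol boronate 3 (not isolated)
Conditions: [Ir(OMe)(cod)]2 (1.5 mol %), 4,4'-di-tert-butyl-2,2'-bipyridine (3 mol %), B2pin2 (0.6 equiv), THF, 80 °C; then 30% H2O2, aq NaOH, 0 °C
Reagents that add atoms: bis(pinacolato)diboron, CC1(C)OB(OC1(C)C)B1OC(C)(C)C(C)(C)O1 (boryl group of 3); hydrogen peroxide, OO (phenol oxygen of 4)
Why: Sterically governed iridium-catalysed aromatic C–H borylation takes the only C–H without an ortho substituent (C5 of the 1,2,3-trioxygenated ring), and basic peroxide oxidation of the C–B bond at that position gives the phenol that becomes O1.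

Step 3
Reactants: 4 4-methoxy-3,5-bis(methoxymethoxy)phenol
Product: 5 2-bromo-4-methoxy-3,5-bis(methoxymethoxy)phenol
Conditions: NBS (1.0 equiv), CH2Cl2, −78 → −20 °C
Reagents that add atoms: N-bromosuccinimide, O=C1CCC(=O)N1Br
Why: In this electrophilic aromatic bromination of a strongly activated phenol the two open ring positions are equivalent by symmetry, so one equivalent of NBS at low temperature should give a single monobromide under acid-free conditions.

Step 4
Reactants: 5 2-bromo-4-methoxy-3,5-bis(methoxymethoxy)phenol; 6 N,2-dimethoxy-N-methylacetamide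
Product: 7 1-[2-hydroxy-5-methoxy-4,6-bis(methoxymethoxy)phenyl]-2-methoxyethan-1-one
Conditions: n-BuLi (2.2 equiv), THF, −78 → −40 °C; 6 (1.3 equiv), −78 → 0 °C; AcOH quench
Reagents that add atoms: none
Why: O-deprotonation and bromine–lithium exchange give the ortho-lithiated lithium phenoxide, which is acylated in a Weinreb ketone synthesis whose chelated tetrahedral adduct prevents a second addition.

Step 5
Reactants: 7 1-[2-hydroxy-5-methoxy-4,6-bis(methoxymethoxy)phenyl]-2-methoxyethan-1-one
Product: 10 3,6-dimethoxy-5,7-bis(methoxymethoxy)-2-methyl-4H-chromen-4-one, via aryl acetate 8 (not isolated), via α-methoxy-1,3-diketone 9 (not isolated)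
Conditions: Ac2O, NaOAc (3 equiv), 140 °C
Reagents that add atoms: acetic anhydride, CC(=O)OC(C)=O
Why: In the Kostanecki–Robinson acylation, long used on ω-methoxy-2-hydroxyacetophenones, O-acetylation, a Baker–Venkataraman-type acyl shift, hemiketalisation through the only free phenol and loss of water close ring C, while the acetate buffer protects the MOM ethers and the position of the free OH fixes the 6-methoxy pattern.

Step 6
Reactants: 11 methyl (R)-3-hydroxy-2-methylpropanoate
Product: 12 methyl (R)-3-[(tert-butyldimethylsilyl)oxy]-2-methylpropanoate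
Conditions: TBSCl, imidazole, CH2Cl2, 0 °C → rt
Reagents that add atoms: tert-butyldimethylsilyl chloride, CC(C)(C)[Si](C)(C)Cl
Why: Imidazole-promoted silylation of the primary alcohol does not touch the stereocenter, which is taken from the chiral pool.

Step 7
Reactants: 12 methyl (R)-3-[(tert-butyldimethylsilyl)oxy]-2-methylpropanoate
Product: 13 (R)-3-[(tert-butyldimethylsilyl)oxy]-2-methylpropanal
Conditions: i-Bu2AlH (1.1 equiv), CH2Cl2, −78 °C; aq KNaC4H4O6 (potassium sodium tartrate)
Reagents that add atoms: none
Why: In this partial ester reduction the tetrahedral aluminium hemiacetal survives at −78 °C and gives the aldehyde only on work-up, and the aldehyde is used at once so that the α-centre does not epimerise.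

Step 8
Reactants: 13 (R)-3-[(tert-butyldimethylsilyl)oxy]-2-methylpropanal
Product: 14 tert-butyl(dimethyl){[(2S)-2-methylbut-3-en-1-yl]oxy}silane
Conditions: Ph3PCH3Br, n-BuLi, THF, 0 °C; 13, −78 °C → rt
Reagents that add atoms: methyltriphenylphosphonium bromide, C[P+](c1ccccc1)(c1ccccc1)c1ccccc1.[Br-]
Why: Wittig methylenation with the non-stabilised ylide is fast at low temperature and adds the carbon missing from the C3 building block without loss of configuration (the descriptor changes to S only through the priority rules).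

Step 9
Reactants: 14 tert-butyl(dimethyl){[(2S)-2-methylbut-3-en-1-yl]oxy}silane
Product: 16 (3S)-4-[(tert-butyldimethylsilyl)oxy]-3-methylbutan-1-ol, via B-alkyl-9-BBN adduct 15 (not isolated)
Conditions: 9-BBN (1.2 equiv), THF, 0 °C → rt; then aq NaOH, 30% H2O2, 0 °C
Reagents that add atoms: 9-borabicyclo[3.3.1]nonane, [H]B1C2CCCC1CCC2 (boryl group of 15); hydrogen peroxide, OO (hydroxyl oxygen of 16)
Why: Anti-Markovnikov hydroboration with the bulky borane places boron on the terminal carbon, and oxidation gives the primary alcohol without touching the stereocenter.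

Step 10
Reactants: 16 (3S)-4-[(tert-butyldimethylsilyl)oxy]-3-methylbutan-1-ol
Product: 17 tert-butyl{[(2S)-4-iodo-2-methylbutyl]oxy}dimethylsilane
Conditions: I2, PPh3, imidazole, CH2Cl2, 0 °C
Reagents that add atoms: iodine, II
Why: Appel-type iodination proceeds by SN2 displacement of the alkoxyphosphonium ion at an unhindered primary carbon two atoms from the stereocenter, under buffered conditions that spare the silyl ether.

Step 11
Reactants: 18 6-methylhept-5-en-2-one
Product: 19 6-methylhept-5-en-2-one N,N-dimethylhydrazone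
Conditions: Me2NNH2 (1.5 equiv), cat. AcOH, EtOH, reflux
Reagents that add atoms: 1,1-dimethylhydrazine, CN(C)N
Why: Acid-catalysed hydrazone condensation converts the methyl ketone into an aza-enolate precursor that alkylates cleanly and only once, unlike the ketone lithium enolate with an unactivated iodide.

Step 12
Reactants: 19 6-methylhept-5-en-2-one N,N-dimethylhydrazone; 17 tert-butyl{[(2S)-4-iodo-2-methylbutyl]oxy}dimethylsilane
Product: 21 (2S)-1-[(tert-butyldimethylsilyl)oxy]-2,10-dimethylundec-9-en-6-one, via alkylated hydrazone 20 (not isolated)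
Conditions: LiN(i-Pr)2 (1.05 equiv), THF, 0 °C; 17, −78 °C → rt; then sat. aq oxalic acid, Et2O, rt
Reagents that add atoms: water, O
Why: In the Corey–Enders hydrazone alkylation, deprotonation occurs at the less substituted (methyl) carbon, SN2 reaction with the primary iodide makes the C5–C4 bond of 21, and mild two-phase hydrolysis frees the ketone while keeping the silyl ether.

Step 13
Reactants: 21 (2S)-1-[(tert-butyldimethylsilyl)oxy]-2,10-dimethylundec-9-en-6-one; 22 ethyl formate
Product: 24 3-[(3S)-4-{[tert-butyl(dimethyl)silyl]oxy}-3-methylbutyl]-5-(3-methylbut-2-en-1-yl)-4H-pyran-4-one, via bis(hydroxymethylene) ketone 23 (not isolated)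
Conditions: NaH (4 equiv), cat. EtOH, 22 (10 equiv), THF, 0 °C → rt; AcOH quench; then PPTS (cat.), 4 Å MS, toluene, 60 °C
Reagents that add atoms: none
Why: Double Claisen formylation acylates both α-methylene carbons (their order is irrelevant), and the bis-enol then loses water under mild acid by addition–elimination of one enol oxygen onto the other enal, the classical route from dialkyl ketones to 3,5-dialkyl-4-pyranones, while PPTS in an aprotic solvent spares the silyl ether and the prenyl alkene.

Step 14
Reactants: 10 3,6-dimethoxy-5,7-bis(methoxymethoxy)-2-methyl-4H-chromen-4-one; 24 3-[(3S)-4-{[tert-butyl(dimethyl)silyl]oxy}-3-methylbutyl]-5-(3-methylbut-2-en-1-yl)-4H-pyran-4-one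
Product: 26 2-{3-[(3S)-4-{[tert-butyl(dimethyl)silyl]oxy}-3-methylbutyl]-4-hydroxy-5-(3-methylbut-2-en-1-yl)phenyl}-3,6-dimethoxy-5,7-bis(methoxymethoxy)-4H-chromen-4-one, via ring-opened formyl enol 25 (not isolated)
Conditions: 10, LiN(SiMe3)2 (1.1 equiv), THF, −78 °C; 24 (1.1 equiv), −78 → 0 °C; then KOt-Bu (3 equiv), t-BuOH/THF, 4 Å MS, 0 → 50 °C; AcOH quench
Reagents that add atoms: none
Why: Proposed new method: the lithium dienolate formed at the 2-methyl group of 10 should add through its exocyclic carbon to an unsubstituted α-carbon (C2 or C6) of 24 (forming C1'–C2'), and the enolate so produced ejects the ring oxygen by E1cB, opening the heterocycle to the enolate of 25. After the switch to KOt-Bu/t-BuOH, which supplies a stronger base, a looser counter-ion and a proton shuttle able to unmask the enolised aldehyde, the CH2 now lying between chromone C2 and the dienone is deprotonated a second time and closes on the formyl carbon (forming C1'–C6'); dehydration and enolisation of the cyclohexadienone give the 4'-phenoxide, and this aromatisation drains all earlier equilibria, the reversible 1,2-adduct included. The nearest known reaction types are the KOt-Bu-promoted conversion of 4-pyranones and pyrylium salts into 4-nitrophenols and nitroarenes with nitromethane, and the alkoxide-promoted condensation of 3-methoxy-2-methylchromones with aldehydes to 2-styrylchromones; what is new is the use of the chromone methyl group as the carbon acid in the ring transformation. Ring B is closed in a 6-(enolexo)-exo-trig aldol mode. No stereocenter is formed, and the (S)-centre of the side chain has no acidifying neighbour and passes through unchanged. The step needs conjugate rather than carbonyl attack and cross- rather than self-condensation: the C4 carbonyl of 24 is hemmed in by its two alkyl neighbours while C2/C6 bear only hydrogen, C2 of the chromone is fully substituted and made electron-rich by the 3-methoxy group, and because the incoming carbon finally bridges C2 and C6 it is immaterial which of them is attacked first.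

Step 15
Reactants: 26 2-{3-[(3S)-4-{[tert-butyl(dimethyl)silyl]oxy}-3-methylbutyl]-4-hydroxy-5-(3-methylbut-2-en-1-yl)phenyl}-3,6-dimethoxy-5,7-bis(methoxymethoxy)-4H-chromen-4-one
Product: 27 5,7-dihydroxy-2-{4-hydroxy-3-[(3S)-4-hydroxy-3-methylbutyl]-5-(3-methylbut-2-en-1-yl)phenyl}-3,6-dimethoxy-4H-chromen-4-one (CNP0156581.1)
Conditions: 1.25 M HCl in MeOH, 0 °C → rt (40 °C if the 7-O-MOM group lags)
Reagents that add atoms: none
Why: Acid-catalysed acetal exchange of the two aryl MOM ethers and methanolysis of the primary silyl ether occur under the dilute methanolic HCl conditions routinely used on C-prenylated flavonoids, which are kept mild so that the ortho-prenylphenol does not cyclise.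

## Compound list

1 | 2-methoxybenzene-1,3-diol (2-methoxyresorcinol) | COc1c(O)cccc1O | starting material
2 | 2-methoxy-1,3-bis(methoxymethoxy)benzene | COCOc1cccc(OCOC)c1OC | intermediate
3 | 2-[4-methoxy-3,5-bis(methoxymethoxy)phenyl]-4,4,5,5-tetramethyl-1,3,2-dioxaborolane | COCOc1cc(cc(OCOC)c1OC)B1OC(C)(C)C(C)(C)O1 | intermediate
4 | 4-methoxy-3,5-bis(methoxymethoxy)phenol | COCOc1cc(O)cc(OCOC)c1OC | intermediate
5 | 2-bromo-4-methoxy-3,5-bis(methoxymethoxy)phenol | COCOc1cc(O)c(Br)c(OCOC)c1OC | intermediate
6 | N,2-dimethoxy-N-methylacetamide | COCC(=O)N(C)OC | starting material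
7 | 1-[2-hydroxy-5-methoxy-4,6-bis(methoxymethoxy)phenyl]-2-methoxyethan-1-one | COCC(=O)c1c(O)cc(OCOC)c(OC)c1OCOC | intermediate
8 | 4-methoxy-2-(methoxyacetyl)-3,5-bis(methoxymethoxy)phenyl acetate | COCC(=O)c1c(OC(C)=O)cc(OCOC)c(OC)c1OCOC | intermediate
9 | 1-[2-hydroxy-5-methoxy-4,6-bis(methoxymethoxy)phenyl]-2-methoxybutane-1,3-dione (racemic at C2) | COC(C(C)=O)C(=O)c1c(O)cc(OCOC)c(OC)c1OCOC | intermediate
10 | 3,6-dimethoxy-5,7-bis(methoxymethoxy)-2-methyl-4H-chromen-4-one | COc1c(OCOC)cc2oc(C)c(OC)c(=O)c2c1OCOC | intermediate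
11 | methyl (R)-3-hydroxy-2-methylpropanoate | COC(=O)[C@H](C)CO | starting material
12 | methyl (R)-3-[(tert-butyldimethylsilyl)oxy]-2-methylpropanoate | COC(=O)[C@H](C)CO[Si](C)(C)C(C)(C)C | intermediate
13 | (R)-3-[(tert-butyldimethylsilyl)oxy]-2-methylpropanal | O=C[C@H](C)CO[Si](C)(C)C(C)(C)C | intermediate
14 | tert-butyl(dimethyl){[(2S)-2-methylbut-3-en-1-yl]oxy}silane | C=C[C@H](C)CO[Si](C)(C)C(C)(C)C | intermediate
15 | 9-[(3S)-4-{[tert-butyl(dimethyl)silyl]oxy}-3-methylbutyl]-9-borabicyclo[3.3.1]nonane | B1(CC[C@H](C)CO[Si](C)(C)C(C)(C)C)C2CCCC1CCC2 | intermediate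
16 | (3S)-4-[(tert-butyldimethylsilyl)oxy]-3-methylbutan-1-ol | OCC[C@H](C)CO[Si](C)(C)C(C)(C)C | intermediate
17 | tert-butyl{[(2S)-4-iodo-2-methylbutyl]oxy}dimethylsilane | ICC[C@H](C)CO[Si](C)(C)C(C)(C)C | intermediate
18 | 6-methylhept-5-en-2-one | CC(=O)CCC=C(C)C | starting material
19 | (E)-6-methylhept-5-en-2-one N,N-dimethylhydrazone | C/C(CCC=C(C)C)=N\N(C)C | intermediate
20 | N,N-dimethylhydrazone of ketone 21 (C=N geometry not fixed) | CN(C)N=C(CCC=C(C)C)CCC[C@H](C)CO[Si](C)(C)C(C)(C)C | intermediate
21 | (2S)-1-[(tert-butyldimethylsilyl)oxy]-2,10-dimethylundec-9-en-6-one | CC(C)=CCCC(=O)CCC[C@H](C)CO[Si](C)(C)C(C)(C)C | intermediate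
22 | ethyl formate | CCOC=O | starting material
23 | bis(hydroxymethylene) derivative of 21 (bis-enol of the 2,4-dialkyl-3-oxopentanedial; enol geometry not fixed) | OC=C(CC=C(C)C)C(=O)C(=CO)CC[C@H](C)CO[Si](C)(C)C(C)(C)C | intermediate
24 | 3-[(3S)-4-{[tert-butyl(dimethyl)silyl]oxy}-3-methylbutyl]-5-(3-methylbut-2-en-1-yl)-4H-pyran-4-one | O=c1c(CC=C(C)C)cocc1CC[C@H](C)CO[Si](C)(C)C(C)(C)C | intermediate
25 | ring-opened Michael adduct, chromon-2-yl–CH2–CH=C(prenyl)–C(=O)–C(=CHOH)–CH2CH2CH(CH3)CH2OTBS (present as its enolate; alkene geometries not fixed) | COc1c(OCOC)cc2oc(CC=C(CC=C(C)C)C(=O)C(=CO)CC[C@H](C)CO[Si](C)(C)C(C)(C)C)c(OC)c(=O)c2c1OCOC | intermediate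
26 | 2-{3-[(3S)-4-{[tert-butyl(dimethyl)silyl]oxy}-3-methylbutyl]-4-hydroxy-5-(3-methylbut-2-en-1-yl)phenyl}-3,6-dimethoxy-5,7-bis(methoxymethoxy)-4H-chromen-4-one | COc1c(OCOC)cc2oc(-c3cc(CC=C(C)C)c(O)c(CC[C@H](C)CO[Si](C)(C)C(C)(C)C)c3)c(OC)c(=O)c2c1OCOC | intermediate
27 | 5,7-dihydroxy-2-{4-hydroxy-3-[(3S)-4-hydroxy-3-methylbutyl]-5-(3-methylbut-2-en-1-yl)phenyl}-3,6-dimethoxy-4H-chromen-4-one (CNP0156581.1) | COc1c(O)cc2oc(-c3cc(CC=C(C)C)c(O)c(CC[C@H](C)CO)c3)c(OC)c(=O)c2c1O | target

## Step count and risks

Total step count: 15. Longest linear sequence: 9 steps (11 → 27 through steps 6–10 and 12–15). The chromone branch contributes 5 steps and the hydrazone 1 step.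

**Risk 1, step 14.**
- Carbonyl addition or mere proton exchange may take the place of conjugate addition.
- The sequence may stall after ring opening because the aldehyde stays locked as its stabilised enolate.
- The hydroxide released in the dehydration may attack ring C.

The fallback builds ring B by cross-coupling and forms ring C of the flavone by Baker–Venkataraman chemistry. It sets out from ketone 7 and borane 15 (made from 14 as in step 9) and comes back at target 27.
- Commercial methyl 3-bromo-4-hydroxybenzoate is iodinated (NIS, cat. TsOH, MeCN) to methyl 3-bromo-4-hydroxy-5-iodobenzoate F1.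
- F1 is protected (MOMCl, i-Pr2NEt) as methyl 3-bromo-5-iodo-4-(methoxymethoxy)benzoate F2.
- A B-alkyl Suzuki–Miyaura coupling with 15 at the more reactive C–I bond (PdCl2(dppf), K3PO4, THF/DMF/H2O) gives methyl 3-bromo-5-[(3S)-4-(tert-butyldimethylsilyloxy)-3-methylbutyl]-4-(methoxymethoxy)benzoate F3.
- Stille coupling with tributyl(3-methylbut-2-enyl)stannane (Pd(PPh3)4, DMF, 90 °C) gives methyl 3-[(3S)-4-(tert-butyldimethylsilyloxy)-3-methylbutyl]-4-(methoxymethoxy)-5-prenylbenzoate F4.
- LiOH hydrolysis gives 3-[(3S)-4-(tert-butyldimethylsilyloxy)-3-methylbutyl]-4-(methoxymethoxy)-5-prenylbenzoic acid F5.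
- Esterification with the phenol of 7 (EDC, DMAP) gives the ring A aryl ester of acid F5 F6.
- Baker–Venkataraman rearrangement (KOt-Bu, THF) gives the 2-methoxy-1,3-diaryl-1,3-diketone F7.
- Cyclodehydration through the only free phenol (cat. PPTS, toluene, 4 Å MS, 80 °C) gives the 4',5,7-tris-O-MOM silyl-protected flavone F8, which is deprotected under the conditions of step 15 to 27.

**Risk 2, step 13.** The second formylation must start from an already anionic β-ketoaldehyde enolate and may stall, while the base slowly decarbonylates the formate. The fallback replaces the anionic Claisen chemistry by neutral thermal aminomethylenation. It sets out from ketone 21 and comes back at pyranone 24.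
- Ketone 21 is heated with excess tert-butoxybis(dimethylamino)methane (neat, 110 °C) to give the 1,5-bis(dimethylamino)-2,4-dialkylpenta-1,4-dien-3-one F9.
- Hydrolysis of one enaminone and addition–elimination onto the other (aq AcOH, THF, 40 °C) close the pyranone 24.

**Risk 3, step 4.** Halogen–metal exchange may be slow on the electron-rich phenoxide, and the aryllithium may be protonated by the α-hydrogens of the amide or alkylated by butyl bromide. The fallback uses directed ortho-metalation of a protected phenol. It sets out from phenol 4, bypasses bromide 5 and comes back at ketone 7.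
- Benzylation (BnBr, K2CO3, DMF) gives 5-(benzyloxy)-2-methoxy-1,3-bis(methoxymethoxy)benzene F10.
- MOM-directed lithiation at either of the two equivalent ring C–H positions (n-BuLi, TMEDA, THF, 0 °C) and acylation with 6 give 1-[2-(benzyloxy)-5-methoxy-4,6-bis(methoxymethoxy)phenyl]-2-methoxyethan-1-one F11.
- Hydrogenolysis (H2, Pd/C, EtOAc), possible here because no alkene is yet present, gives 7.

## Further compounds

F1 | step 14 | methyl 3-bromo-4-hydroxy-5-iodobenzoate | COC(=O)c1cc(Br)c(O)c(I)c1
F2 | step 14 | methyl 3-bromo-5-iodo-4-(methoxymethoxy)benzoate | COCOc1c(Br)cc(cc1I)C(=O)OC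
F3 | step 14 | methyl 3-bromo-5-[(3S)-4-(tert-butyldimethylsilyloxy)-3-methylbutyl]-4-(methoxymethoxy)benzoate | COCOc1c(Br)cc(cc1CC[C@H](C)CO[Si](C)(C)C(C)(C)C)C(=O)OC
F4 | step 14 | methyl 3-[(3S)-4-(tert-butyldimethylsilyloxy)-3-methylbutyl]-4-(methoxymethoxy)-5-prenylbenzoate | COCOc1c(CC=C(C)C)cc(cc1CC[C@H](C)CO[Si](C)(C)C(C)(C)C)C(=O)OC
F5 | step 14 | 3-[(3S)-4-(tert-butyldimethylsilyloxy)-3-methylbutyl]-4-(methoxymethoxy)-5-prenylbenzoic acid | COCOc1c(CC=C(C)C)cc(cc1CC[C@H](C)CO[Si](C)(C)C(C)(C)C)C(=O)O
F6 | step 14 | ring A aryl ester of acid F5 | COCC(=O)c1c(OC(=O)c2cc(CC=C(C)C)c(OCOC)c(CC[C@H](C)CO[Si](C)(C)C(C)(C)C)c2)cc(OCOC)c(OC)c1OCOC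
F7 | step 14 | 2-methoxy-1,3-diaryl-1,3-diketone (epimers at C2) | COC(C(=O)c1cc(CC=C(C)C)c(OCOC)c(CC[C@H](C)CO[Si](C)(C)C(C)(C)C)c1)C(=O)c1c(O)cc(OCOC)c(OC)c1OCOC
F8 | step 14 | 4',5,7-tris-O-MOM silyl-protected flavone | COc1c(OCOC)cc2oc(-c3cc(CC=C(C)C)c(OCOC)c(CC[C@H](C)CO[Si](C)(C)C(C)(C)C)c3)c(OC)c(=O)c2c1OCOC
F9 | step 13 | 1,5-bis(dimethylamino)-2,4-dialkylpenta-1,4-dien-3-one from 21 | CN(C)C=C(CC=C(C)C)C(=O)C(=CN(C)C)CC[C@H](C)CO[Si](C)(C)C(C)(C)C
F10 | step 4 | 5-(benzyloxy)-2-methoxy-1,3-bis(methoxymethoxy)benzene | COCOc1cc(OCc2ccccc2)cc(OCOC)c1OC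
F11 | step 4 | 1-[2-(benzyloxy)-5-methoxy-4,6-bis(methoxymethoxy)phenyl]-2-methoxyethan-1-one | COCC(=O)c1c(OCc2ccccc2)cc(OCOC)c(OC)c1OCOC
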